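**Retrosynthetic overview**

1. The C7–O–CH2 ether is cut (Mitsunobu) into 7-hydroxy-6,8-dimethoxycoumarin 13 and the (2R,3R)-epoxy diol 20.
2. The route rests on ring A of the coumarin: C6, C7, C8 and C8a each carry oxygen, followed by C5–H and C4a–C. A squarate-derived 4-alkenyl-4-methoxycyclobutenone (6) delivers exactly this pattern by 4π opening and 6π closure, giving phenol 9 with a masked formyl group at the future C4a.
3. The pyranone ring is closed second, by Wittig olefination–lactonization of salicylaldehyde 10. The C7 methoxy group, para to the enoate, is then cleaved selectively.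
4. Side chain: the distal alkene of geranyl acetate is epoxidized and transposed to the (E)-allylic tertiary alcohol by selenide opening and selenoxide elimination. Sharpless epoxidation with D-(−)-tartrate then sets C2 and C3 and forms the oxirane.
5. Ring order: ring A (step 3), lactone ring (step 5), oxirane (step 10); the two halves are joined in step 11.

Key step: step 3

Assumption: geranyl acetate, the commercial acetate of geraniol, is taken as the terpene starting material because the ester deactivates the 2,3-alkene toward peracid.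

**Route**

Step 1
Reactants: 1 3,3-diethoxyprop-1-yne
Product: 2 tributyl[(1E)-3,3-diethoxyprop-1-en-1-yl]stannane
Conditions: Bu3SnH (slight excess), AIBN (cat.), neat, 85 °C; distillation or chromatography on Et3N-deactivated silica
Reagents that add atoms: tributyltin hydride, CCCC[SnH](CCCC)CCCC
Why: Radical hydrostannylation of a terminal alkyne puts tin on the terminal carbon, and reversible stannyl-radical addition on continued heating should equilibrate the vinylstannane toward the E isomer.

Step 2
Reactants: 2 tributyl[(1E)-3,3-diethoxyprop-1-en-1-yl]stannane; 3 dimethyl squarate (3,4-dimethoxycyclobut-3-ene-1,2-dione)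
Product: 6 4-[(1E)-3,3-diethoxyprop-1-en-1-yl]-2,3,4-trimethoxycyclobut-2-en-1-one (racemic), via alkenyllithium 4 (not isolated), via lithium alkoxide 5 (not isolated)
Conditions: n-BuLi (slightly less than 2), THF, −78 °C; cannulated into 3, THF, −78 °C; MeOTf, −78 → 0 °C; aq. NaHCO3; Et3N-deactivated silica
Reagents that add atoms: methyl trifluoromethanesulfonate, COS(=O)(=O)C(F)(F)F
Why: Tin–lithium exchange keeps the E geometry, the alkenyllithium adds 1,2 to one squarate carbonyl, and the tertiary lithium alkoxide is O-methylated in situ by MeOTf so that the acid-sensitive carbinol is never handled.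

Step 3
Reactants: 6 4-[(1E)-3,3-diethoxyprop-1-en-1-yl]-2,3,4-trimethoxycyclobut-2-en-1-one (racemic)
Product: 9 6-(diethoxymethyl)-2,3,4-trimethoxyphenol, via dienylketene 7 (not isolated), via cyclohexadienone 8 (not isolated)
Conditions: degassed p-xylene (0.02 M), 138 °C, Ar, base-washed glassware
Reagents that add atoms: none
Why: Thermal conrotatory 4π opening of the cyclobutenone breaks the C1–C4 bond and gives dienylketene 7, whose ketene carbon bonds to the acetal-bearing alkene terminus in a 6π electrocyclization to dienone 8, and enolization then gives phenol 9. The closest known reaction type is the Moore rearrangement of 4-alkenyl-4-alkoxycyclobutenones from squarate esters into polyoxygenated phenols. Ring A closes as a six-membered carbocycle by disrotatory 6π electrocyclic closure, which forms the future C4a–C8a bond. No stereocentre is created, because the sp3 carbon of 8 is lost on tautomerization and the C4 centre of 6 becomes planar. The step needs torquoselective opening with the 4-methoxy group turning outward and the alkenyl group inward so that the alkene lies cis to the ketene, and the donor oxygen substituent at C4 secures this. The placement of the free phenol beside the acetal carbon, then three methoxy groups in a row and C–H last, follows from the connectivity of 6 and cannot be scrambled.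

Step 4
Reactants: 9 6-(diethoxymethyl)-2,3,4-trimethoxyphenol
Product: 10 2-hydroxy-3,4,5-trimethoxybenzaldehyde
Conditions: 1 M HCl, THF, rt (crude 9 taken on directly)
Reagents that add atoms: water, O
Why: Acid-catalysed acetal hydrolysis leaves the aryl methyl ethers and the phenol untouched, and any material that has lost ethanol from the acetal should converge on the same aldehyde on hydration.

Step 5
Reactants: 10 2-hydroxy-3,4,5-trimethoxybenzaldehyde
Product: 12 6,7,8-trimethoxycoumarin (6,7,8-trimethoxy-2H-chromen-2-one), via hydroxycinnamate ester 11 (not isolated)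
Conditions: Ph3P=CHCO2Et (1.3 equiv), PhNEt2, reflux (ca. 215 °C)
Reagents that add atoms: ethyl (triphenylphosphoranylidene)acetate, CCOC(=O)C=P(c1ccccc1)(c1ccccc1)c1ccccc1
Why: Wittig olefination of the salicylaldehyde gives the o-hydroxycinnamate, which at this temperature isomerizes to the Z ester and lactonizes with loss of ethanol (Wittig olefination–lactonization), closing the pyranone ring.

Step 6
Reactants: 12 6,7,8-trimethoxycoumarin
Product: 13 7-hydroxy-6,8-dimethoxycoumarin (isofraxidin)
Conditions: NaSEt (2.5 equiv), DMF, 100 °C; then 1 M HCl, 0 °C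
Reagents that add atoms: none
Why: SN2 O-demethylation by thiolate should select the C7 methoxy group, since its phenoxide is the best leaving group (para to the C4a–C4=C3–C2=O enoate) and it is the central, twisted methoxy of the three, while acidification re-closes any lactone opened by thiolate.

Step 7
Reactants: 14 geranyl acetate [(2E)-3,7-dimethylocta-2,6-dien-1-yl acetate]
Product: 15 (2E)-5-(3,3-dimethyloxiran-2-yl)-3-methylpent-2-en-1-yl acetate (racemic)
Conditions: mCPBA (1.05 equiv), NaHCO3, CH2Cl2, 0 °C
Reagents that add atoms: 3-chloroperoxybenzoic acid, OOC(=O)c1cccc(Cl)c1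
Why: Prilezhaev epoxidation is chemoselective for the electron-rich distal trisubstituted alkene because the 2,3-alkene is deactivated by the allylic acetate.

Step 8
Reactants: 15 (2E)-5-(3,3-dimethyloxiran-2-yl)-3-methylpent-2-en-1-yl acetate (racemic)
Product: 16 (2E)-5-(3,3-dimethyloxiran-2-yl)-3-methylpent-2-en-1-ol (racemic)
Conditions: K2CO3 (0.2 equiv), MeOH, 0 °C → rt
Reagents that add atoms: none
Why: Base-catalysed transesterification removes the acetate under conditions that do not open the trisubstituted epoxide.

Step 9
Reactants: 16 (2E)-5-(3,3-dimethyloxiran-2-yl)-3-methylpent-2-en-1-ol (racemic)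
Product: 19 (2E,5E)-3,7-dimethylocta-2,5-diene-1,7-diol, via hydroxy selenide 17 (not isolated), via selenoxide 18 (not isolated)
Conditions: PhSeSePh (0.6 equiv), NaBH4 (1.3 equiv), EtOH, rt; then 16, reflux; then THF, 30% H2O2 (small excess), 0 °C → rt
Reagents that add atoms: none
Why: The selenolate opens the epoxide by SN2 attack at the less hindered C6, and syn elimination of the derived selenoxide can only use the C5 hydrogens because C7 carries none, which should give the E alkene next to the tertiary alcohol (epoxide to allylic alcohol transposition).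

Step 10
Reactants: 19 (2E,5E)-3,7-dimethylocta-2,5-diene-1,7-diol
Product: 20 [(2R,3R)-3-[(2E)-4-hydroxy-4-methylpent-2-en-1-yl]-3-methyloxiran-2-yl]methanol
Conditions: Ti(OiPr)4 (10 mol%), D-(−)-diethyl tartrate (12 mol%), TBHP (anhydrous, in isooctane, 1.5 equiv), 4 Å MS, CH2Cl2, −20 °C
Reagents that add atoms: tert-butyl hydroperoxide, CC(C)(C)OO
Why: Sharpless asymmetric epoxidation of the primary E-allylic alcohol with D-(−)-tartrate delivers oxygen to the face that makes both C2 and C3 R (opposite to the (2S,3S) outcome of L-(+)-tartrate), the E geometry fixes their relative configuration, and the 5,6-alkene next to the tertiary alcohol is a poor substrate and should remain.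

Step 11
Reactants: 13 7-hydroxy-6,8-dimethoxycoumarin; 20 [(2R,3R)-3-[(2E)-4-hydroxy-4-methylpent-2-en-1-yl]-3-methyloxiran-2-yl]methanol
Product: 21 7-{[(2R,3R)-3-[(2E)-4-hydroxy-4-methylpent-2-en-1-yl]-3-methyloxiran-2-yl]methoxy}-6,8-dimethoxy-2H-chromen-2-one (target)
Conditions: PPh3, DIAD, THF, 0 °C → rt
Reagents that add atoms: none
Why: In this Mitsunobu etherification the acidic phenol displaces the activated primary hydroxyl at C1, which is not a stereocentre, so C2 and C3 are untouched, the tertiary alcohol does not react and the neutral conditions spare epoxide and lactone.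

**Compound list**

1 | 3,3-diethoxyprop-1-yne | CCOC(OCC)C#C | starting material
2 | tributyl[(1E)-3,3-diethoxyprop-1-en-1-yl]stannane | CCCC[Sn](CCCC)(CCCC)/C=C/C(OCC)OCC | intermediate
3 | dimethyl squarate (3,4-dimethoxycyclobut-3-ene-1,2-dione) | COC1=C(OC)C(=O)C1=O | starting material
4 | [(1E)-3,3-diethoxyprop-1-en-1-yl]lithium | [Li]/C=C/C(OCC)OCC | intermediate
5 | lithium 1-[(1E)-3,3-diethoxyprop-1-en-1-yl]-2,3-dimethoxy-4-oxocyclobut-2-en-1-olate (racemic) | [Li+].[O-]C1(/C=C/C(OCC)OCC)C(OC)=C(OC)C1=O | intermediate
6 | 4-[(1E)-3,3-diethoxyprop-1-en-1-yl]-2,3,4-trimethoxycyclobut-2-en-1-one (racemic) | COC1=C(OC)C(OC)(/C=C/C(OCC)OCC)C1=O | intermediate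
7 | (3Z,5E)-7,7-diethoxy-2,3,4-trimethoxyhepta-1,3,5-trien-1-one | O=C=C(OC)/C(OC)=C(OC)\C=C\C(OCC)OCC | intermediate
8 | 6-(diethoxymethyl)-2,3,4-trimethoxycyclohexa-2,4-dien-1-one (racemic) | O=C1C(OC)=C(OC)C(OC)=CC1C(OCC)OCC | intermediate
9 | 6-(diethoxymethyl)-2,3,4-trimethoxyphenol | CCOC(OCC)c1cc(OC)c(OC)c(OC)c1O | intermediate
10 | 2-hydroxy-3,4,5-trimethoxybenzaldehyde | O=Cc1cc(OC)c(OC)c(OC)c1O | intermediate
11 | ethyl (2Z)-3-(2-hydroxy-3,4,5-trimethoxyphenyl)prop-2-enoate | CCOC(=O)/C=C\c1cc(OC)c(OC)c(OC)c1O | intermediate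
12 | 6,7,8-trimethoxy-2H-chromen-2-one | COc1cc2ccc(=O)oc2c(OC)c1OC | intermediate
13 | 7-hydroxy-6,8-dimethoxy-2H-chromen-2-one (isofraxidin) | COc1cc2ccc(=O)oc2c(OC)c1O | intermediate
14 | geranyl acetate [(2E)-3,7-dimethylocta-2,6-dien-1-yl acetate] | CC(C)=CCC/C(C)=C/COC(C)=O | starting material
15 | (2E)-5-(3,3-dimethyloxiran-2-yl)-3-methylpent-2-en-1-yl acetate (racemic) | CC(=O)OC/C=C(\C)CCC1OC1(C)C | intermediate
16 | (2E)-5-(3,3-dimethyloxiran-2-yl)-3-methylpent-2-en-1-ol (racemic) | OC/C=C(\C)CCC1OC1(C)C | intermediate
17 | (2E)-3,7-dimethyl-6-(phenylselanyl)oct-2-ene-1,7-diol (racemic) | OC/C=C(\C)CCC([Se]c1ccccc1)C(C)(C)O | intermediate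
18 | (2E)-3,7-dimethyl-6-(phenylseleninyl)oct-2-ene-1,7-diol (mixture of diastereomers) | OC/C=C(\C)CCC([Se](=O)c1ccccc1)C(C)(C)O | intermediate
19 | (2E,5E)-3,7-dimethylocta-2,5-diene-1,7-diol | OC/C=C(\C)C/C=C/C(C)(C)O | intermediate
20 | [(2R,3R)-3-[(2E)-4-hydroxy-4-methylpent-2-en-1-yl]-3-methyloxiran-2-yl]methanol | OC[C@H]1O[C@]1(C)C/C=C/C(C)(C)O | intermediate
21 | 7-{[(2R,3R)-3-[(2E)-4-hydroxy-4-methylpent-2-en-1-yl]-3-methyloxiran-2-yl]methoxy}-6,8-dimethoxy-2H-chromen-2-one | COc1cc2ccc(=O)oc2c(OC)c1OC[C@H]1O[C@]1(C)C/C=C/C(C)(C)O | target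

**Step count**

Total steps: 11. Longest linear sequence: 7 steps (steps 1, 2, 3, 4, 5, 6, 11). The side-chain branch runs through steps 7, 8, 9, 10 and joins in step 11.

**Steps most likely to fail, with fallbacks**

1. Step 3 (key step). The cascade may be diverted by thermal loss of ethanol from the acetal beside the newly formed phenol, followed by oligomerization, or by incomplete inward rotation of the substituted alkenyl group. The fallback takes the acetal out of the thermolysis and adds the formyl carbon afterwards.
 - It sets out from 3. Vinylmagnesium bromide (THF, −78 °C) should give 4-ethenyl-4-hydroxy-2,3-dimethoxycyclobut-2-en-1-one F1.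
 - Methylation (MeI, Ag2O, K2CO3, MeCN) should give 4-ethenyl-2,3,4-trimethoxycyclobut-2-en-1-one F2.
 - Thermolysis in refluxing toluene should pass through (3Z)-2,3,4-trimethoxyhexa-1,3,5-trien-1-one F3 and 2,3,4-trimethoxycyclohexa-2,4-dien-1-one F4 to 2,3,4-trimethoxyphenol F5.
 - Magnesium-mediated ortho-formylation (MgCl2, Et3N, paraformaldehyde, MeCN, reflux) at the only free ortho position then returns to the route at 10.

2. Step 6. The thiolate may add to C4 or open the lactone without clean re-closure, or a second methyl ether may be cleaved. The fallback removes the methyl group before the lactone exists and by a Lewis-acid mechanism.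
 - It sets out from 10. AlCl3 in CH2Cl2 (rt) should cleave the methoxy group para to the chelated formyl group, giving 2,4-dihydroxy-3,5-dimethoxybenzaldehyde F6.
 - Wittig olefination–lactonization (Ph3P=CHCO2Et, 2.5 equiv, PhNEt2, reflux) through ethyl (2Z)-3-(2,4-dihydroxy-3,5-dimethoxyphenyl)prop-2-enoate F7 then gives 13 directly, bypassing 12.

3. Step 11. With the doubly ortho-substituted phenol, attack on the alkoxyphosphonium ion may be slow, so that the hydrazide anion alkylates instead or the epoxide is opened on forcing. The fallback replaces the redox condensation by a plain phenoxide alkylation.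
 - It sets out from 20. TsCl, Et3N and DMAP (cat.) in CH2Cl2 at 0 °C should sulfonylate only the primary alcohol, giving [(2R,3R)-3-[(2E)-4-hydroxy-4-methylpent-2-en-1-yl]-3-methyloxiran-2-yl]methyl 4-methylbenzenesulfonate F8.
 - Reaction of F8 with 13 and Cs2CO3 in DMF at 40 °C by SN2 at the primary carbon returns to the route at 21, with C2 and C3 untouched.

Further compounds
F1 | step 3 | 4-ethenyl-4-hydroxy-2,3-dimethoxycyclobut-2-en-1-one (racemic) | C=CC1(O)C(OC)=C(OC)C1=O
F2 | step 3 | 4-ethenyl-2,3,4-trimethoxycyclobut-2-en-1-one (racemic) | C=CC1(OC)C(OC)=C(OC)C1=O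
F3 | step 3 | (3Z)-2,3,4-trimethoxyhexa-1,3,5-trien-1-one | O=C=C(OC)/C(OC)=C(OC)\C=C
F4 | step 3 | 2,3,4-trimethoxycyclohexa-2,4-dien-1-one | O=C1CC=C(OC)C(OC)=C1OC
F5 | step 3 | 2,3,4-trimethoxyphenol | COc1ccc(O)c(OC)c1OC
F6 | step 6 | 2,4-dihydroxy-3,5-dimethoxybenzaldehyde | O=Cc1cc(OC)c(O)c(OC)c1O
F7 | step 6 | ethyl (2Z)-3-(2,4-dihydroxy-3,5-dimethoxyphenyl)prop-2-enoate | CCOC(=O)/C=C\c1cc(OC)c(O)c(OC)c1O
F8 | step 11 | [(2R,3R)-3-[(2E)-4-hydroxy-4-methylpent-2-en-1-yl]-3-methyloxiran-2-yl]methyl 4-methylbenzenesulfonate | Cc1ccc(cc1)S(=O)(=O)OC[C@H]1O[C@]1(C)C/C=C/C(C)(C)O
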